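**Retrosynthetic overview**
1. Locants (abyssomicin numbering): C1 lactone C=O, C2=C3(OH) enol, C4(Me), C5H2, C6(Me), C7 ketone, C8H, C9H2, C10H, C11(OH), C12(Me)(O), C13(Me), C14H2, C15 (lactone O), C16 (ether O, quaternary). Enabling feature: the eight-membered carbocycle C2–C3–C4–C5–C6–C7–C8–C16 is a cyclooctane-1,5-dione (C3 enolised, C7 keto) whose carbonyls are 1,5-related along both arms, so C5–C6 and C2–C16 are both β-to-α′ Michael bonds.
2. Key disconnection: a head-to-tail double Michael addition (formal [4+4]) of two α′-donor/β-acceptor enones, the methacryloylacetate ester on O–C15 and the cyclic vinylogous ester C16(O)=C8–C7(=O). C2→C16 closes the γ-lactone and C6→C5 closes the cyclooctane; a benzyl ester on C6 (removed at the end) makes C6 the donor.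
3. Tricyclic precursor: the oxygen bridge C12–O–C16 comes from anti opening of a C11–C12 epoxide by the C16 enol oxygen; the cyclopentane comes from acylation of a β-keto ester dianion by a lactone (C8–C16) and a reductive Knoevenagel closure (C8–C9).
4. Cyclohexene C10–C15 (stereocentres C10, C13, C15): BINOL-templated Diels–Alder/lactonisation of a dienol with methyl acrylate; C15–OH and the epoxide by enolate oxidation and directed epoxidation.
5. Ring order: cyclohexene + temporary γ-lactone → cyclopentanone → 2-oxabicyclo[2.2.2]octane → γ-lactone + cyclooctane (key step) → hydrogenolysis/decarboxylation.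

Key step: step 16

Assumption 1: the C4 and C6 methyl-bearing centres, each α to a carbonyl of the eight-membered ring, are taken to hold their thermodynamically preferred configuration in the natural product (both methyl groups pseudo-equatorial, cis to each other and to H8), so the route sets them by equilibration.
Assumption 2: (R)-BINOL is taken to give the antipode drawn for lactone 7; if the template shows the opposite sense, (S)-BINOL is used.

**Route**

Step 1
Reactants: 1 (E)-2-methylbut-2-enal (tiglic aldehyde); 2 triethyl phosphonoacetate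
Product: 3 ethyl (2E,4E)-4-methylhexa-2,4-dienoate
Conditions: NaH, THF, 0 °C → rt
Reagents that add atoms: none
Why: Horner–Wadsworth–Emmons olefination with a stabilised phosphonate should give the new (2E) alkene while the (E) geometry of the aldehyde is kept.

Step 2
Reactants: 3 ethyl (2E,4E)-4-methylhexa-2,4-dienoate
Product: 4 (2E,4E)-4-methylhexa-2,4-dien-1-ol
Conditions: DIBAL-H (2.2 equiv), CH2Cl2, −78 °C; Rochelle salt work-up
Reagents that add atoms: none
Why: DIBAL-H 1,2-reduction of a conjugated ester should give the dienol without touching the diene.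

Step 3
Reactants: 4 (2E,4E)-4-methylhexa-2,4-dien-1-ol; 5 methyl acrylate
Product: 7 all-cis 5,6-dimethyl-3a,6,7,7a-tetrahydro-2-benzofuran-1(3H)-one (cis-fused γ-lactone), via Diels–Alder hydroxy ester 6 (not isolated)
Conditions: Me2Zn (1.0 equiv), (R)-BINOL (0.3 equiv), MeMgBr (1.0 equiv), CH2Cl2, 0 °C → rt; aq. NH4Cl
Reagents that add atoms: none
Why: Lewis-acid-templated Diels–Alder reaction: the dienyl alkoxide and the acrylate carbonyl are held on a Zn/Mg–BINOL template, which should enforce the regiochemistry (acrylate α-carbon to C10), the endo mode (C9, C16 and the C13 methyl all cis) and, through the BINOL, the absolute configuration at C10, C13 and C15, after which the alkoxide closes the cis-fused lactone.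

Step 4
Reactants: 7 cis-fused lactone
Product: 8 7a-hydroxy lactone (C15–OH on the face of the former C15–H)
Conditions: KHMDS, THF, −78 °C; 2-(phenylsulfonyl)-3-phenyloxaziridine; aq. NH4Cl
Reagents that add atoms: 2-(phenylsulfonyl)-3-phenyloxaziridine, O=S(=O)(c1ccccc1)N1OC1c1ccccc1
Why: Enolate oxidation (Davis oxaziridine) should occur on the convex face, anti to the C13 methyl, which is the face that keeps the γ-lactone cis-fused and so sets C15.

Step 5
Reactants: 8 7a-hydroxy lactone
Product: 9 4,5-epoxy-7a-hydroxy lactone (oxirane syn to C15–OH, anti to the C13 methyl)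
Conditions: VO(acac)2 (cat.), t-BuOOH, CH2Cl2, 0 °C → rt
Reagents that add atoms: tert-butyl hydroperoxide, CC(C)(C)OO
Why: Hydroxyl-directed epoxidation of the homoallylic alcohol should deliver oxygen syn to C15–OH, setting C11 and the face from which C12 will later be inverted.

Step 6
Reactants: 9 epoxy hydroxy lactone
Product: 10 C15 triethylsilyl ether of 9
Conditions: TESOTf, 2,6-lutidine, CH2Cl2, −78 → 0 °C
Reagents that add atoms: triethylsilyl trifluoromethanesulfonate, CC[Si](CC)(CC)OS(=O)(=O)C(F)(F)F
Why: Silyl triflate silylation protects the tertiary α-hydroxyl so that no α-ketol alkoxide is present in the strongly basic step 8.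

Step 7
Reactants: 11 ethyl 2-methyl-3-oxobutanoate; 12 benzyl alcohol
Product: 13 benzyl 2-methyl-3-oxobutanoate
Conditions: DMAP (0.1 equiv), toluene, reflux with removal of ethanol
Reagents that add atoms: none
Why: DMAP-catalysed transesterification of a β-keto ester is driven by distilling off ethanol.

Step 8
Reactants: 10 silyl ether lactone; 13 benzyl 2-methyl-3-oxobutanoate
Product: 14 benzyl 5-(epoxycyclohexyl)-2-methyl-3,5-dioxopentanoate (ring-opened triketo ester with C9 CH2OH, C15 OTES, C11–C12 epoxide)
Conditions: 13 (3 equiv), LDA (6 equiv), THF, −78 → 0 °C; then 10, −78 → −20 °C; AcOH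
Reagents that add atoms: none
Why: Claisen-type acylation of the terminal (γ) carbon of the β-keto ester dianion by the non-enolisable lactone carbonyl should form C8–C16 and free the C9 alkoxide, the product being shielded from further attack as its polyanion.

Step 9
Reactants: 14 hydroxy triketo ester
Product: 15 C9 aldehyde of 14
Conditions: Dess–Martin periodinane, NaHCO3, CH2Cl2, 0 °C; used crude
Reagents that add atoms: none
Why: Buffered Dess–Martin oxidation of the primary alcohol should leave the epoxide, silyl ether and 1,3-dicarbonyl units intact.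

Step 10
Reactants: 15 aldehyde
Product: 17 cis-fused epoxy hydrindanone with the C8 (3-benzyloxy-2-methyl-3-oxopropanoyl) group (2-acylcyclopentanone), via alkylidene diketone 16 (not isolated)
Conditions: L-proline (0.2 equiv), Hantzsch ester (1.2 equiv), CH2Cl2, rt
Reagents that add atoms: none
Why: Amine-catalysed intramolecular Knoevenagel condensation of the most acidic carbon (C8, between the two ketones) with the C9 aldehyde closes the cyclopentene (only the cis-disposed C9/C16 pair can cyclise), and Hantzsch ester transfer hydrogenation reduces the alkylidene 1,3-diketone in situ.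

Step 11
Reactants: 17 epoxy 2-acylcyclopentanone
Product: 18 tricyclic vinylogous ester (2-oxabicyclo[2.2.2]octane fused to a cyclopentene, C16(O)=C8–C7(=O), free C11–OH, C15 OTES)
Conditions: CSA (0.05 equiv), CH2Cl2, 0 °C
Reagents that add atoms: none
Why: Acid-catalysed intramolecular epoxide opening: the C16 carbonyl/enol oxygen attacks the tertiary carbon C12 anti to the oxirane (six-membered closure to the oxabicyclo[2.2.2]octane with inversion at C12, leaving C11–OH anti to the bridge) and loss of the C8 proton gives the vinylogous ester, as known for enolised 1,3-dicarbonyl oxygens on such cyclohexene oxides.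

Step 12
Reactants: 18 tricyclic vinylogous ester
Product: 20 C11 benzyl carbonate with free tertiary C15–OH, via silyl ether carbonate 19 (not isolated)
Conditions: benzyl chloroformate, pyridine, DMAP (cat.), CH2Cl2, 0 °C → rt; then HF·pyridine, THF, 0 °C
Reagents that add atoms: benzyl chloroformate, O=C(Cl)OCc1ccccc1
Why: Chloroformate acylation of the only free hydroxyl followed by fluoride desilylation differentiates the two hydroxyls without relying on a selectivity.

Step 13
Reactants: 21 tert-butyl acetate; 22 methacrolein
Product: 23 tert-butyl 3-hydroxy-4-methylpent-4-enoate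
Conditions: LDA, THF, −78 °C; then 22; aq. NH4Cl
Reagents that add atoms: none
Why: Aldol addition of the lithium ester enolate to the enal should occur 1,2 at −78 °C.

Step 14
Reactants: 23 tert-butyl 3-hydroxy-4-methylpent-4-enoate
Product: 24 tert-butyl 4-methyl-3-oxopent-4-enoate (Nazarov-type β-keto ester)
Conditions: Dess–Martin periodinane, CH2Cl2, 0 °C → rt
Reagents that add atoms: none
Why: Dess–Martin oxidation of the allylic alcohol gives the enone β-keto ester under non-basic conditions that do not polymerise it.

Step 15
Reactants: 20 tertiary alcohol; 24 tert-butyl 4-methyl-3-oxopent-4-enoate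
Product: 26 C15 4-methyl-3-oxopent-4-enoate ester of 20 (key-step precursor), via acylketene 25 (not isolated)
Conditions: 24 (4 equiv), toluene, 110 °C, N2 sweep to remove t-BuOH
Reagents that add atoms: none
Why: Thermal transacylation of a tert-butyl β-keto ester: loss of tert-butanol gives acylketene 25, which is trapped by the tertiary C15 hydroxyl, a known way to acylate hindered alcohols under neutral conditions.

Step 16
Reactants: 26 key-step precursor
Product: 28 6-(benzyloxycarbonyl)-11-O-(benzyloxycarbonyl)abyssomicin N (C6 configuration immaterial), via mono-Michael lactone 27 (not isolated)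
Conditions: Cs2CO3 (1.0 equiv), MeCN (0.005 M), 25 → 50 °C; AcOH
Reagents that add atoms: none
Why: Proposed new method: Cs2CO3 ionises the C2 methylene of the methacryloylacetate, whose enolate adds 5-exo-trig to C16, the β-carbon of the vinylogous ester held three atoms away through O–C15, giving the cis-fused γ-lactone 27; the C8/C7 enolate so formed relays its charge by proton transfer to the far more acidic C6 β-keto ester position, whose enolate adds 8-endo-trig to the unsubstituted C5 terminus of the methacryloyl enone, and the C4 enolate is protonated so that the product rests as the C2=C3 enol. The closest known reaction types are the Cs2CO3-mediated double Michael annulation of 3-oxopent-4-enoate (Nazarov-type) esters with enones, which closes six-membered rings through the α-carbon of the acceptor, and the intramolecular Michael lactonisation of acetoacetates of γ-hydroxy enones; here the second addition is rerouted to the α′-carbon, so the head-to-tail union of the two enone units gives the cyclooctane-1,5-dione. C16 is fixed by the ester tether (C2 can reach only the face of C16 syn to the C15 oxygen), C8 by reversible protonation with only the cis-fused epimer able to reach C5, C4 by reversible protonation α to C3, and C6 becomes a quaternary centre whose configuration is erased in step 17. The step needs C6 and not C8 to attack C5 (eight- versus six-membered ring): the benzyl ester makes C6 the only doubly activated, unhindered donor of the C7 ketone, whereas C8 would have to form a quaternary centre next to quaternary C16. High dilution suppresses intermolecular addition, every event before the last C–C bond is reversible, and the opposite order of the two additions would converge on the same product.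

Step 17
Reactants: 28 bis-benzyl protected abyssomicin N
Product: 30 abyssomicin N, via diacid 29 (not isolated)
Conditions: H2 (1 atm), Pd/C, EtOAc, 25 °C; then 40 °C; then Et3N (0.1 equiv), MeOH, 25 °C
Reagents that add atoms: none
Why: Hydrogenolysis cleaves the benzyl ester and the benzyl carbonate, the β-keto acid and the carbonic half ester lose CO2, and C6 is set by ketonisation of the released enol and mild base equilibration α to C7 (C4 likewise α to C3) toward the arrangement with both methyl groups pseudo-equatorial and cis to H8.

**Compound list**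
1 | (E)-2-methylbut-2-enal (tiglic aldehyde) | C/C=C(\C)C=O | starting material
2 | triethyl phosphonoacetate | CCOC(=O)CP(=O)(OCC)OCC | starting material
3 | ethyl (2E,4E)-4-methylhexa-2,4-dienoate | C/C=C(C)/C=C/C(=O)OCC | intermediate
4 | (2E,4E)-4-methylhexa-2,4-dien-1-ol | C/C=C(C)/C=C/CO | intermediate
5 | methyl acrylate | C=CC(=O)OC | starting material
6 | methyl all-cis 2-(hydroxymethyl)-4,5-dimethylcyclohex-3-ene-1-carboxylate | COC(=O)[C@@H]1C[C@H](C)C(C)=C[C@@H]1CO | intermediate
7 | all-cis 5,6-dimethyl-3a,6,7,7a-tetrahydro-2-benzofuran-1(3H)-one | O=C1OC[C@H]2C=C(C)[C@@H](C)C[C@@H]12 | intermediate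
8 | 7a-hydroxy lactone (C15–OH cis to H10) | O=C1OC[C@H]2C=C(C)[C@@H](C)C[C@@]12O | intermediate
9 | 4,5-epoxy-7a-hydroxy lactone (oxirane syn to OH) | O=C1OC[C@H]2[C@@H]3O[C@]3(C)[C@@H](C)C[C@@]12O | intermediate
10 | C15 triethylsilyl ether of 9 | O=C1OC[C@H]2[C@@H]3O[C@]3(C)[C@@H](C)C[C@@]12O[Si](CC)(CC)CC | intermediate
11 | ethyl 2-methyl-3-oxobutanoate | CCOC(=O)C(C)C(C)=O | starting material
12 | benzyl alcohol | OCc1ccccc1 | starting material
13 | benzyl 2-methyl-3-oxobutanoate | CC(=O)C(C)C(=O)OCc1ccccc1 | intermediate
14 | ring-opened hydroxy triketo ester (C9 CH2OH, C15 OTES, C11–C12 epoxide) | OC[C@H]1[C@@H]2O[C@]2(C)[C@@H](C)C[C@@]1(O[Si](CC)(CC)CC)C(=O)CC(=O)C(C)C(=O)OCc1ccccc1 | intermediate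
15 | C9 aldehyde of 14 | O=C[C@H]1[C@@H]2O[C@]2(C)[C@@H](C)C[C@@]1(O[Si](CC)(CC)CC)C(=O)CC(=O)C(C)C(=O)OCc1ccccc1 | intermediate
16 | alkylidene diketone (2-acylcyclopent-2-enone, C8=C9) | O=C1C(C(=O)C(C)C(=O)OCc2ccccc2)=C[C@H]2[C@@H]3O[C@]3(C)[C@@H](C)C[C@@]12O[Si](CC)(CC)CC | intermediate
17 | cis-fused epoxy hydrindanone, C8 acylated (C8 and C6 epimeric/enolised) | O=C1C(C(=O)C(C)C(=O)OCc2ccccc2)C[C@H]2[C@@H]3O[C@]3(C)[C@@H](C)C[C@@]12O[Si](CC)(CC)CC | intermediate
18 | tricyclic vinylogous ester, C11–OH, C15 OTES | CC[Si](CC)(CC)O[C@]12C[C@H](C)[C@]3(C)OC1=C(C(=O)C(C)C(=O)OCc4ccccc4)C[C@H]2[C@@H]3O | intermediate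
19 | C11 benzyl carbonate of 18 | CC[Si](CC)(CC)O[C@]12C[C@H](C)[C@]3(C)OC1=C(C(=O)C(C)C(=O)OCc4ccccc4)C[C@H]2[C@@H]3OC(=O)OCc1ccccc1 | intermediate
20 | tricyclic vinylogous ester, free C15–OH, C11 benzyl carbonate | O[C@]12C[C@H](C)[C@]3(C)OC1=C(C(=O)C(C)C(=O)OCc4ccccc4)C[C@H]2[C@@H]3OC(=O)OCc1ccccc1 | intermediate
21 | tert-butyl acetate | CC(=O)OC(C)(C)C | starting material
22 | methacrolein | C=C(C)C=O | starting material
23 | tert-butyl 3-hydroxy-4-methylpent-4-enoate | C=C(C)C(O)CC(=O)OC(C)(C)C | intermediate
24 | tert-butyl 4-methyl-3-oxopent-4-enoate | C=C(C)C(=O)CC(=O)OC(C)(C)C | intermediate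
25 | (2-methylacryloyl)ketene | C=C(C)C(=O)C=C=O | intermediate
26 | C15 4-methyl-3-oxopent-4-enoate ester of 20 | C=C(C)C(=O)CC(=O)O[C@]12C[C@H](C)[C@]3(C)OC1=C(C(=O)C(C)C(=O)OCc4ccccc4)C[C@H]2[C@@H]3OC(=O)OCc1ccccc1 | intermediate
27 | cis-fused γ-lactone from C2–C16 addition (C2, C8, C6 unassigned) | C=C(C)C(=O)C1C(=O)O[C@]23C[C@H](C)[C@]4(C)O[C@]12C(C[C@H]3[C@@H]4OC(=O)OCc3ccccc3)C(=O)C(C)C(=O)OCc1ccccc1 | intermediate
28 | 6-(benzyloxycarbonyl)-11-O-(benzyloxycarbonyl)abyssomicin N (C6 unassigned) | CC1(C(=O)OCc2ccccc2)C[C@H](C)/C(O)=C2/C(=O)O[C@]34C[C@H](C)[C@]5(C)O[C@]23[C@@H](C[C@H]4[C@@H]5OC(=O)OCc2ccccc2)C1=O | intermediate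
29 | 6-carboxy-11-O-carboxy abyssomicin N | CC1(C(=O)O)C[C@H](C)/C(O)=C2/C(=O)O[C@]34C[C@H](C)[C@]5(C)O[C@]23[C@@H](C[C@H]4[C@@H]5OC(=O)O)C1=O | intermediate
30 | abyssomicin N | C[C@@H]1C[C@H](C)/C(O)=C2/C(=O)O[C@]34C[C@H](C)[C@]5(C)O[C@]23[C@@H](C[C@H]4[C@@H]5O)C1=O | target

**Step count and risks**
Total: 17 steps. Longest linear sequence: 14 steps (steps 1–6, 8–12, 15–17).

Most likely to fail:

1. Step 16 (proposed new method). The eight-membered closure may be outrun by intermolecular Michael addition or by six-membered closure through C8, or 27 may revert by β-elimination of the bridging oxygen. Fallback in known chemistry, from 20 back to 28, which forms C5–C6 first and intermolecularly. Et3N-catalysed Michael addition of the C6 β-keto ester of 20 to methacrolein 22 should give the aldehyde F1. Bromoacetyl bromide and pyridine then esterify the C15 hydroxyl to the bromoacetate F2. A SmI2-mediated intramolecular Reformatsky reaction (THF, −78 °C, high dilution) closes the eleven-membered β-hydroxy lactone F3. Dess–Martin oxidation gives the macrocyclic β-keto lactone F4. Cs2CO3 in MeCN then has to effect only the transannular 5-exo Michael addition of C2 to C16, which returns the route to 28.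

2. Step 17. Ketonisation at C6 may be unselective and equilibration at C4 and C6 may not favour the natural arrangement, leaving epimers at the methyl-bearing centres. Fallback from 28 directly to 30: the control element is changed from thermodynamic to reagent-controlled kinetic protonation. The Pd/C–H2 debenzylation/decarboxylation is run in the presence of a cinchona amino alcohol as chiral proton shuttle (cinchonine or cinchonidine, whichever matches the substrate), a known enantioselective decarboxylative protonation of benzyl β-keto esters, with no base treatment afterwards. This fallback makes no new compound (F0).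

3. Step 8. Addition of the dianion to the hindered, α-silyloxy lactone carbonyl may be slow, or the lactol alkoxide may revert to the lactone on work-up. Fallback from 10 back to 15, replacing the Claisen acylation by an aldol addition to the aldehyde oxidation level. DIBAL-H (CH2Cl2, −78 °C) reduces 10 to the lactol F5. The dianion of 13 (excess) adds to its open hydroxy aldehyde form to give the diol F6. Excess Dess–Martin periodinane oxidises both carbinols (C16 to the ketone, C9 to the aldehyde) and delivers 15.

**Further compounds**
F1 | step 16 | C6 Michael adduct of 20 with methacrolein (C3 aldehyde) | O[C@]12C[C@H](C)[C@]3(C)OC1=C(C(=O)C(C)(CC(C)C=O)C(=O)OCc4ccccc4)C[C@H]2[C@@H]3OC(=O)OCc1ccccc1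
F2 | step 16 | C15 bromoacetate of F1 | O=C(CBr)O[C@]12C[C@H](C)[C@]3(C)OC1=C(C(=O)C(C)(CC(C)C=O)C(=O)OCc4ccccc4)C[C@H]2[C@@H]3OC(=O)OCc1ccccc1
F3 | step 16 | eleven-membered β-hydroxy lactone | OC1CC(=O)O[C@]23C[C@H](C)[C@]4(C)OC2=C(C[C@H]3[C@@H]4OC(=O)OCc2ccccc2)C(=O)C(C)(C(=O)OCc2ccccc2)CC1C
F4 | step 16 | eleven-membered β-keto lactone | O=C1CC(=O)O[C@]23C[C@H](C)[C@]4(C)OC2=C(C[C@H]3[C@@H]4OC(=O)OCc2ccccc2)C(=O)C(C)(C(=O)OCc2ccccc2)CC1C
F0 | step 17 | none | none
F5 | step 8 | lactol from 10 | OC1OC[C@H]2[C@@H]3O[C@]3(C)[C@@H](C)C[C@@]12O[Si](CC)(CC)CC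
F6 | step 8 | aldol diol (C16 carbinol, C9 CH2OH) | OC[C@H]1[C@@H]2O[C@]2(C)[C@@H](C)C[C@@]1(O[Si](CC)(CC)CC)C(O)CC(=O)C(C)C(=O)OCc1ccccc1
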